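The oxane ring (O1; C2 bears the arylethyl chain, C4 the hydroxyl, C6 the trioxygenated aryl) is cut at C3–C4 and C5–C6, which frees C4–C5 as an ethyne 1,2-dianion. In one flask sodium acetylide opens (S)-epoxide 5 at C3 and the derived alkynide adds to aryl aldehyde 7 at C6; the precursors are thus acyclic and carry one stereocentre. The feature used is the two-carbon C4–C5 bridge between methylene C3 (next to ether carbon C2) and benzylic C6. The ynediol hides the ring: Meyer–Schuster transposition moves the benzylic oxygen from C6 to C4, the C2 hydroxyl closes onto C6, and the epoxide stereocentre alone controls C6 and C4.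

Key step: step 3

Remark on the chemistry: diol 10 is carried as a mixture of epimers at its propargylic carbinol carbon, because step 4 erases that centre; 1, 2, 6 and 8 are taken as purchased.

Step 1
Reactants: 1 4-(benzyloxy)-3-methoxybenzyl chloride; 2 (S)-epichlorohydrin
Product: 5 (2S)-2-{2-[4-(benzyloxy)-3-methoxyphenyl]ethyl}oxirane, via benzylic Grignard reagent 3 (not isolated), via chlorohydrin magnesium alkoxide 4 (not isolated)
Conditions: Mg turnings, THF, 0 °C to rt; then 2, CuI (10 mol %), −40 °C to 0 °C; then aq. NaOH, rt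
Reagents that add atoms: none
Why: Copper-catalysed Grignard opening of the epoxide of 2 at its unsubstituted ring carbon, followed by Williamson-type closure of the chlorohydrin alkoxide, should give 5 with the stereocentre (the later C2, S) taken unchanged from the chiral pool, since no bond to it is made or broken.

Step 2
Reactants: 6 3,4-dihydroxy-5-methoxybenzaldehyde
Product: 7 3,4-bis(benzyloxy)-5-methoxybenzaldehyde
Conditions: BnBr (2.3 equiv), K2CO3, DMF, 60 °C
Reagents that add atoms: benzyl bromide, BrCc1ccccc1
Why: Williamson ether synthesis on both phenols should give 7; benzyl ethers are chosen because they should tolerate acetylide, butyllithium, toluenesulfonic acid and borohydride and leave together in step 6.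

Step 3
Reactants: 5 (2S)-2-{2-[4-(benzyloxy)-3-methoxyphenyl]ethyl}oxirane; 8 sodium acetylide; 7 3,4-bis(benzyloxy)-5-methoxybenzaldehyde
Product: 10 (5S)-1-[3,4-bis(benzyloxy)-5-methoxyphenyl]-7-[4-(benzyloxy)-3-methoxyphenyl]hept-2-yne-1,5-diol (epimers at C1), via homopropargylic sodium alkoxide 9 (not isolated)
Conditions: 8 (1.2 equiv), DMSO, rt; then THF, n-BuLi (1.0 equiv), 0 °C; then 7 (1.3 equiv), 0 °C to rt; aq. NH4Cl
Reagents that add atoms: none
Why: Acetylide 8 attacks the unsubstituted ring carbon C3 of 5 in an SN2 epoxide opening (C3–C4), the alkoxide 9 so formed is metallated at its terminal alkyne carbon C5 by dimsyl lithium made in the flask from n-BuLi, and the alkynide adds to the carbonyl carbon C6 of 7 (C5–C6); the closest known reaction types are the alkylation of metal acetylides by terminal epoxides and the Favorskii-type 1,2-addition of alkynides to aldehydes, here run as a three-component linchpin coupling with ethyne as a 1,2-dianion. No ring is closed in this step. The C2 stereocentre of 5 is untouched because attack occurs at the neighbouring methylene, and the new carbinol centre at C6 forms without control, which is harmless because step 4 turns this carbon into an sp2 centre before resetting it. The step needs regioselective opening at the less hindered epoxide carbon, secured by the base-only SN2 regime without Lewis acid, and clean C-metallation of the alkyne instead of propargyl–allene isomerisation, secured by one full equivalent of strong base at 0 °C before the aldehyde is added. Chemoselectivity in the last stage rests on 7 being non-enolisable and on the small excess of 8, so that the alkynide derived from 9 is the main nucleophile that meets the aldehyde.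

Step 4
Reactants: 10 (5S)-1-[3,4-bis(benzyloxy)-5-methoxyphenyl]-7-[4-(benzyloxy)-3-methoxyphenyl]hept-2-yne-1,5-diol
Product: 12 (2S,6S)-2-[3,4-bis(benzyloxy)-5-methoxyphenyl]-6-{2-[4-(benzyloxy)-3-methoxyphenyl]ethyl}oxan-4-one, via hydroxy enone 11 (not isolated)
Conditions: p-TsOH·H2O (10 mol %), wet ClCH2CH2Cl, 50 °C, high dilution
Reagents that add atoms: none
Why: Acid-catalysed Meyer–Schuster rearrangement (ionisation of the electron-rich benzylic propargylic alcohol, return of water at C4, allenol–enone tautomerism) should give enone 11, whose C2 hydroxyl then adds to C6 in a reversible 6-endo-trig oxa-Michael cyclisation, so that C6 is set as S under thermodynamic control with both ring substituents equatorial (2,6-cis).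

Step 5
Reactants: 12 (2S,6S)-2-[3,4-bis(benzyloxy)-5-methoxyphenyl]-6-{2-[4-(benzyloxy)-3-methoxyphenyl]ethyl}oxan-4-one
Product: 13 (2S,4R,6S)-2-[3,4-bis(benzyloxy)-5-methoxyphenyl]-6-{2-[4-(benzyloxy)-3-methoxyphenyl]ethyl}oxan-4-ol
Conditions: NaBH4, MeOH/THF, −20 °C
Reagents that add atoms: none
Why: Borohydride reduction of the chair oxan-4-one by axial hydride attack (small reagent, torsional control, both 2,6-substituents equatorial) should give the equatorial all-cis alcohol and so set C4 as R.

Step 6
Reactants: 13 (2S,4R,6S)-2-[3,4-bis(benzyloxy)-5-methoxyphenyl]-6-{2-[4-(benzyloxy)-3-methoxyphenyl]ethyl}oxan-4-ol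
Product: 14 (2S,4R,6S)-2-(3,4-dihydroxy-5-methoxyphenyl)-6-[2-(4-hydroxy-3-methoxyphenyl)ethyl]oxan-4-ol
Conditions: H2 (1 atm), 10% Pd/C, EtOAc, rt
Reagents that add atoms: none
Why: Catalytic hydrogenolysis should cleave the three aryl benzyl ethers much faster than the cyclic benzylic C6–O1 ether, so the reaction is stopped after uptake of three equivalents of hydrogen and no stereocentre is touched.

Compound list
1 | 4-(benzyloxy)-3-methoxybenzyl chloride | COc1cc(CCl)ccc1OCc1ccccc1 | starting material
2 | (S)-epichlorohydrin, (2S)-2-(chloromethyl)oxirane | ClC[C@@H]1CO1 | starting material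
3 | [4-(benzyloxy)-3-methoxybenzyl]magnesium chloride | COc1cc(C[Mg]Cl)ccc1OCc1ccccc1 | intermediate
4 | chloromagnesium alkoxide of (2S)-4-[4-(benzyloxy)-3-methoxyphenyl]-1-chlorobutan-2-ol | COc1cc(CC[C@H](O[Mg]Cl)CCl)ccc1OCc1ccccc1 | intermediate
5 | (2S)-2-{2-[4-(benzyloxy)-3-methoxyphenyl]ethyl}oxirane | COc1cc(CC[C@H]2CO2)ccc1OCc1ccccc1 | intermediate
6 | 3,4-dihydroxy-5-methoxybenzaldehyde | COc1cc(C=O)cc(O)c1O | starting material
7 | 3,4-bis(benzyloxy)-5-methoxybenzaldehyde | O=Cc1cc(OCc2ccccc2)c(OCc2ccccc2)c(OC)c1 | intermediate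
8 | sodium acetylide | [Na+].[C-]#C | starting material
9 | sodium alkoxide of (3S)-1-[4-(benzyloxy)-3-methoxyphenyl]hex-5-yn-3-ol | COc1cc(CC[C@H]([O-])CC#C)ccc1OCc1ccccc1.[Na+] | intermediate
10 | (5S)-1-[3,4-bis(benzyloxy)-5-methoxyphenyl]-7-[4-(benzyloxy)-3-methoxyphenyl]hept-2-yne-1,5-diol, both C1 epimers | COc1cc(CC[C@H](O)CC#CC(O)c2cc(OCc3ccccc3)c(OCc3ccccc3)c(OC)c2)ccc1OCc1ccccc1 | intermediate
11 | (1E,5S)-1-[3,4-bis(benzyloxy)-5-methoxyphenyl]-7-[4-(benzyloxy)-3-methoxyphenyl]-5-hydroxyhept-1-en-3-one | COc1cc(CC[C@H](O)CC(=O)/C=C/c2cc(OCc3ccccc3)c(OCc3ccccc3)c(OC)c2)ccc1OCc1ccccc1 | intermediate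
12 | (2S,6S)-2-[3,4-bis(benzyloxy)-5-methoxyphenyl]-6-{2-[4-(benzyloxy)-3-methoxyphenyl]ethyl}oxan-4-one (2,6-cis) | COc1cc(CC[C@H]2CC(=O)C[C@@H](c3cc(OCc4ccccc4)c(OCc4ccccc4)c(OC)c3)O2)ccc1OCc1ccccc1 | intermediate
13 | (2S,4R,6S)-2-[3,4-bis(benzyloxy)-5-methoxyphenyl]-6-{2-[4-(benzyloxy)-3-methoxyphenyl]ethyl}oxan-4-ol (all-cis) | COc1cc(CC[C@H]2C[C@@H](O)C[C@@H](c3cc(OCc4ccccc4)c(OCc4ccccc4)c(OC)c3)O2)ccc1OCc1ccccc1 | intermediate
14 | (2S,4R,6S)-2-(3,4-dihydroxy-5-methoxyphenyl)-6-[2-(4-hydroxy-3-methoxyphenyl)ethyl]oxan-4-ol (all-cis) | COc1cc(CC[C@H]2C[C@@H](O)C[C@@H](c3cc(O)c(O)c(OC)c3)O2)ccc1O | target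

Total step count: 6. Longest linear sequence: 5 steps (steps 1, 3, 4, 5 and 6, from 1); step 2 is a one-step branch.

Steps most likely to fail

1. Step 3. In the basic DMSO medium, proton exchange between alkoxide and alkyne can set off propargyl–allene isomerisation of the terminal alkyne, and acetylide left from the first stage competes for the aldehyde, so the second bond may form incompletely. The fallback sets out from 5 and comes back at 10. Epoxide 5 would be opened with lithium (trimethylsilyl)acetylide and BF3·OEt2 in THF at −78 °C (Yamaguchi–Hirao alkynylation) to give the trimethylsilyl alkynol F1. K2CO3 in MeOH would remove the silyl group and give the terminal alkynol F2, which is purified. Its O,C-dilithio derivative (n-BuLi, 2.1 equiv, THF, −78 °C) would then add to 7 to give 10.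

2. Step 4. The propargylic cation may be captured between molecules (ether formation, alkylation of the electron-rich arenes), or the C2 hydroxyl of 11 may be lost by β-elimination before it adds to C6. The fallback sets out from 5 and comes back at 12. Epoxide 5 would be opened by 2-lithio-2-methyl-1,3-dithiane (Corey–Seebach alkylation; n-BuLi, THF, −30 °C) to give the hydroxy dithiane F3. MeI and CaCO3 in aqueous MeCN would unmask the β-hydroxy methyl ketone F4. LiN(i-Pr)2 and Me3SiCl (THF, −78 °C, internal quench) would give the bis-silyl compound F5, which carries the kinetic terminal silyl enol ether. F5 and 7 with Me3SiOTf in CH2Cl2 at −78 °C would form the oxocarbenium ion at C6 and close the ring through C5 (silyl enol ether Prins cyclisation, chair transition state with equatorial substituents) to give 12.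

3. Step 1. Wurtz homocoupling can occur while the electron-rich benzylic Grignard reagent forms, and partial attack at the chloromethyl carbon of 2 would deliver the enantiomeric epoxide and lower the optical purity. The fallback sets out from 1 and comes back at 5. Chloride 1 would be coupled with allylmagnesium chloride (THF, 0 °C) to give the butenylarene F6, which mCPBA would epoxidise to the racemic oxirane F7. Jacobsen hydrolytic kinetic resolution (water, 0.55 equiv, with the enantiomer of the chiral (salen)Co(OAc) catalyst that hydrolyses the (R)-epoxide) would leave 5.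

Further compounds
F1 | step 3 | (3S)-1-[4-(benzyloxy)-3-methoxyphenyl]-6-(trimethylsilyl)hex-5-yn-3-ol | COc1cc(CC[C@H](O)CC#C[Si](C)(C)C)ccc1OCc1ccccc1
F2 | step 3 | (3S)-1-[4-(benzyloxy)-3-methoxyphenyl]hex-5-yn-3-ol | COc1cc(CC[C@H](O)CC#C)ccc1OCc1ccccc1
F3 | step 4 | (2S)-4-[4-(benzyloxy)-3-methoxyphenyl]-1-(2-methyl-1,3-dithian-2-yl)butan-2-ol | COc1cc(CC[C@H](O)CC2(C)SCCCS2)ccc1OCc1ccccc1
F4 | step 4 | (4S)-6-[4-(benzyloxy)-3-methoxyphenyl]-4-hydroxyhexan-2-one | COc1cc(CC[C@H](O)CC(C)=O)ccc1OCc1ccccc1
F5 | step 4 | (4S)-6-[4-(benzyloxy)-3-methoxyphenyl]-2,4-bis(trimethylsilyloxy)hex-1-ene | COc1cc(CC[C@H](O[Si](C)(C)C)CC(=C)O[Si](C)(C)C)ccc1OCc1ccccc1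
F6 | step 1 | 1-(benzyloxy)-4-(but-3-en-1-yl)-2-methoxybenzene | COc1cc(CCC=C)ccc1OCc1ccccc1
F7 | step 1 | racemic 2-{2-[4-(benzyloxy)-3-methoxyphenyl]ethyl}oxirane | COc1cc(CCC2CO2)ccc1OCc1ccccc1
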